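## Structural features

Propolin B is a flavanone: ring C is a chroman-4-one fused to ring A, a phloroglucinol ring with hydroxyls at C5 and C7, and ring B (a catechol) is attached at C2. Ring B carries at C5′, ortho to the 4′-hydroxyl, an (E)-7-hydroxy-3,7-dimethyloct-2-enyl chain, which is a geranyl unit hydrated at its distal alkene. C2 is the only stereocentre (S), so no neighbouring centre can relay or correct its configuration. C2 is benzylic, bears the ring oxygen and lies β to the C4 ketone, so it can be lost by base-induced opening to the 2′-hydroxychalcone or by ionisation under acid. The other fragile groups are the free phenols, the E-trisubstituted alkene (ortho-allylic to a phenol, so prone to acid-induced chroman formation) and the tertiary alcohol (prone to dehydration). The real difficulty is to set C2 absolutely while preventing the C4 carbonyl from undoing it, and to carry the acid-sensitive chain to the end. The key step uses the 1,3-relationship of the C4 carbonyl and the C2 benzylic oxygen across C3. C4 enters as a masked acyl anion on ring A and C2–C3 as a terminal oxirane on ring B, so C3–C4 is formed without touching the C2–O bond.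

## Logic of the disconnections

27 to 26: the four phenolic O–CH2 acetal bonds are restored. The phenols must be masked against organolithium reagents and against the Mitsunobu step, and one kind of ether on all four allows a single final operation. Nothing is gained in skeleton. The forward step needs an acid mild enough to spare the alkene, the tertiary alcohol and C2.

26 to 25: the C4 carbonyl is traced back to its dithioketal. Keeping C4 masked through ring closure removes every enolisable position, so neither elimination to a chalcone nor base-induced ring opening can occur. The forward unmasking must be neither basic nor oxidising.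

25 to 24: the O1–C2 bond of ring C is cut. This opens the heterocycle to an acyclic phenol with a secondary benzylic alcohol. The forward closure must be a clean SN2 with inversion, so 24 must carry the (R) carbinol and ionisation at the benzylic carbon must be suppressed.

24 to 23: one ortho oxygen of ring A and the tertiary alcohol are returned to their protected forms (O–CH2 and O–Si bonds). With C4 still a dithiane, a carbonyl cannot direct the release of a single ortho oxygen. That oxygen therefore carries a fluoride-labile silylethoxymethyl group from the start, while the other ring oxygens carry methoxymethyl groups. The forward step needs fluoride to cleave one acetal and leave four.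

23 to 21 and 16 (through 22): the C3–C4 bond is cut. This is the only cut that divides the molecule into its ring A and ring B halves while leaving the C2–O bond and its configuration intact. It reduces the problem to an aryl dithiane and an aryl oxirane. The forward step demands metalation at the dithiane carbon and attack at the CH2 terminus of the oxirane. The configurational bookkeeping is consistent: the (S)-oxirane becomes the (R)-carbinol with unchanged geometry, and the later inversion gives (2S).

21 to 19 and 20, then 19 to 18 to 17: the two C–S bonds and then the ring A O–CH2 bonds are cut in turn. The intramolecular hydrogen bond in 17 distinguishes one ortho hydroxyl, so the two kinds of acetal can be placed in order. The thioacetalisation must not ionise the acetal ethers.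

16 to 15 to 14: the oxirane is traced to the racemate and then, by cutting its C–CH2 bond, to an aldehyde. The aldehyde carbon becomes C2 and one methylene is added. The price is a resolution that discards at least half of the material, so it must be highly selective on an electron-rich aryl oxirane.

14 to 10 and 6 (through 11, 12 and 13): the aryl–C1″ bond is cut. This joins the terpenoid chain to ring B at the carbon that carried bromine. The forward step needs an aryl metal that attacks the primary allylic carbon and keeps the E alkene, with the aldehyde masked during metalation.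

10 to 9 to 8 to 7: the acetal C–O bonds, the two O–CH2 bonds and the O–CH3 bond are traced back. This leads to a commodity bromo aldehyde that already has the 1,3,4,5 substitution pattern of ring B. The demethylation must spare the aldehyde and the bromide.

6 to 5 to 4 to 3 to 1 (through 2): the C–Br, the O–Si and the tertiary C–O bonds are traced back. The E alkene and the whole carbon chain come from a terpene ester. The only demand is hydration of the distal alkene and not the allylic one.

## Other disconnections considered

Alternative 1: The cut is O1–C8a. In the forward direction the C2 alkoxide of bromo diol A2 would be arylated intramolecularly under copper catalysis (CuI with 1,10-phenanthroline and a carbonate base, hot toluene). This gives flavan-4-ol A1, which one further oxidation at C4 would convert into 26.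
- In favour: the C2–O bond is never broken, so the configuration is retained by mechanism. On stereochemical fidelity of the ring closure this is better than the chosen plan, which must carry out an SN2 displacement at an electron-rich benzylic carbon. It is the equal of the chosen plan in keeping C4 at a non-enolisable oxidation level during closure.
- Against: ring A must carry bromine in place of one ortho oxygen, which a symmetrical phloroglucinol aldehyde does not provide. The bromide is electron-rich and flanked by a branched substituent, so it is a poor partner for copper-mediated C–O coupling. The stereocentre of A2 still needs an asymmetric step of its own.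
- Step economy: with the extra oxidation, no better than the chosen plan.

Alternative 2: The cut is C4″–C5″ with transposition of the alkene. Allylic alcohol A4 and an orthoacetate, heated with a trace of carboxylic acid, would form a ketene acetal that rearranges through a chair transition state to ester A3 with the E C2″=C3″ alkene.
- In favour: the alkene geometry is set predictably and does not depend on the isomeric purity of a terpene feedstock. On control of alkene geometry it is the equal of the chosen plan, and better if Z isomer in commercial 1 proved inseparable.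
- Against: A3 is far from the target chain. Its ester carbon (C6″) must be reduced and C7″ with its two methyls and hydroxyl added, at least three further steps. The arene of A3 lacks the C1′ carbon, whose electrophilic introduction would compete with the alkene. The plan contributes nothing to the C2 problem.
- Step economy: the chosen plan obtains the complete chain in four steps from 1 and is clearly shorter.

Alternative 3: The cut is the C2–H bond, with flavone A6 as precursor. A chiral bisphosphine-ligated copper hydride (a copper salt, the ligand and a silane) would deliver hydride to C2, and protonation of the enolate at C3 would give A5, which is identical with 26.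
- In favour: all intermediates before the last C–H bond are flat and achiral, the assembly of A6 is short and convergent, nothing is lost in a resolution, and the stereocentre is made last. On step economy and material throughput this is better than the chosen plan. The two plans are equal in converging on the same protected flavanone and the same final step.
- Against: A6 is a vinylogous ester further deactivated by two ring A oxygens, so conjugate hydride delivery should be slow and 1,2-reduction may compete. Facial discrimination on a 2-aryl chromone of this substitution is not established. The enolate can open to a chalcone phenoxide and erase the new centre.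
- Comparison: the chosen plan is better in predictability, since its configuration derives from a resolution of known sense and two stereospecific substitutions.

Key step: step 14

Assumption: the hydrolytic kinetic resolution is taken to follow its usual sense for terminal oxiranes, so the (S,S)-cobalt salen acetate should hydrolyse the (R)-oxirane in 15 and leave 16; should a trial show the opposite sense, the (R,R)-complex is used.

## Route

Step 1
Reactants: 1 geranyl acetate
Product: 3 (2E)-7-hydroxy-3,7-dimethyloct-2-en-1-yl acetate, via alkylmercury acetate 2 (not isolated)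
Conditions: Hg(OAc)2, THF–H2O (1:1), rt; then NaBH4, 3 M NaOH, 0 °C
Reagents that add atoms: water, O
Why: Oxymercuration–demercuration (Markovnikov hydration): divalent mercury attacks the electron-richer C6=C7 alkene, the C2=C3 alkene being deactivated inductively by the allylic acetate, and water opens the mercurinium ion at the tertiary carbon. Cold borohydride then replaces mercury by hydrogen, so C6 ends as CH2 and no stereocentre remains.

Step 2
Reactants: 3 (2E)-7-hydroxy-3,7-dimethyloct-2-en-1-yl acetate
Product: 4 (2E)-3,7-dimethyl-7-(triethylsilyloxy)oct-2-en-1-yl acetate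
Conditions: TESOTf, 2,6-lutidine, CH2Cl2, −78 → 0 °C
Reagents that add atoms: triethylsilyl trifluoromethanesulfonate, CC[Si](CC)(CC)OS(=O)(=O)C(F)(F)F
Why: Silyl ether formation; a hindered tertiary alcohol needs the silyl triflate, and the ester is inert. The ether removes the only acidic proton of the chain before the organometallic steps.

Step 3
Reactants: 4 (2E)-3,7-dimethyl-7-(triethylsilyloxy)oct-2-en-1-yl acetate
Product: 5 (2E)-3,7-dimethyl-7-(triethylsilyloxy)oct-2-en-1-ol
Conditions: K2CO3 (cat.), MeOH, 0 °C → rt
Reagents that add atoms: none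
Why: Base-catalysed transesterification frees the primary allylic alcohol; a tertiary triethylsilyl ether is too hindered to be cleaved by carbonate in methanol.

Step 4
Reactants: 5 (2E)-3,7-dimethyl-7-(triethylsilyloxy)oct-2-en-1-ol
Product: 6 {[(6E)-8-bromo-2,6-dimethyloct-6-en-2-yl]oxy}triethylsilane
Conditions: CBr4, PPh3, CH2Cl2, 0 °C
Reagents that add atoms: carbon tetrabromide, BrC(Br)(Br)Br
Why: Appel reaction: the alkoxyphosphonium ion is displaced by bromide at the primary allylic carbon under neutral conditions, so the E alkene and the silyl ether are kept. The bromide is used without storage.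

Step 5
Reactants: 7 5-bromovanillin
Product: 8 3-bromo-4,5-dihydroxybenzaldehyde
Conditions: AlCl3, pyridine, CH2Cl2, reflux; then aq. HCl
Reagents that add atoms: none
Why: Lewis-acid-assisted O-demethylation: aluminium binds the phenoxide and the neighbouring methoxy oxygen, and pyridine removes the activated methyl group. The aldehyde and the aryl bromide are not affected.

Step 6
Reactants: 8 3-bromo-4,5-dihydroxybenzaldehyde
Product: 9 3-bromo-4,5-bis(methoxymethoxy)benzaldehyde
Conditions: MOMCl, iPr2NEt, CH2Cl2, 0 °C → rt
Reagents that add atoms: chloromethyl methyl ether, COCCl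
Why: O-alkylation of both phenols (acetal ether formation) gives base-stable groups that survive organolithium reagents, fluoride and the Mitsunobu step and leave together in mild acid at the end.

Step 7
Reactants: 9 3-bromo-4,5-bis(methoxymethoxy)benzaldehyde
Product: 10 1-bromo-5-(dimethoxymethyl)-2,3-bis(methoxymethoxy)benzene
Conditions: HC(OMe)3, MeOH, PPTS (cat.), rt; then Et3N
Reagents that add atoms: trimethyl orthoformate, COC(OC)OC
Why: Acid-catalysed acetalisation masks the aldehyde against n-BuLi. Pyridinium tosylate at room temperature ionises the aldehyde-derived oxocarbenium ion easily but is too weak to cleave formaldehyde acetals on an electron-poor ring.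

Step 8
Reactants: 10 1-bromo-5-(dimethoxymethyl)-2,3-bis(methoxymethoxy)benzene; 6 {[(6E)-8-bromo-2,6-dimethyloct-6-en-2-yl]oxy}triethylsilane
Product: 14 3-[(2E)-3,7-dimethyl-7-(triethylsilyloxy)oct-2-en-1-yl]-4,5-bis(methoxymethoxy)benzaldehyde, via aryllithium 11 (not isolated), via arylcopper 12 (not isolated), via coupled dimethyl acetal 13 (not isolated)
Conditions: n-BuLi, THF, −78 °C; CuBr·SMe2, −78 → −40 °C; 6, −78 → 0 °C; then 10% aq. citric acid, THF, rt
Reagents that add atoms: water, O
Why: Bromine–lithium exchange (assisted by the ortho acetal oxygen), transmetalation to monovalent copper and allylic substitution at the primary α-carbon of 6; the γ-carbon is fully substituted, so direct displacement with retention of the E alkene is expected. Dilute citric acid hydrolyses only the benzaldehyde dimethyl acetal, which ionises many orders of magnitude faster than the methoxymethyl ethers.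

Step 9
Reactants: 14 3-[(2E)-3,7-dimethyl-7-(triethylsilyloxy)oct-2-en-1-yl]-4,5-bis(methoxymethoxy)benzaldehyde
Product: 15 rac-2-{3-[(2E)-3,7-dimethyl-7-(triethylsilyloxy)oct-2-en-1-yl]-4,5-bis(methoxymethoxy)phenyl}oxirane
Conditions: Me3S+ I−, KOtBu, DMSO–THF, 0 °C → rt
Reagents that add atoms: trimethylsulfonium iodide, C[S+](C)C.[I-]
Why: Corey–Chaykovsky epoxidation: the sulfonium ylide adds to the non-enolisable aldehyde and the betaine closes to the terminal oxirane with loss of dimethyl sulfide. The new stereocentre is formed racemic and is resolved in the next step.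

Step 10
Reactants: 15 rac-2-{3-[(2E)-3,7-dimethyl-7-(triethylsilyloxy)oct-2-en-1-yl]-4,5-bis(methoxymethoxy)phenyl}oxirane
Product: 16 (2S)-2-{3-[(2E)-3,7-dimethyl-7-(triethylsilyloxy)oct-2-en-1-yl]-4,5-bis(methoxymethoxy)phenyl}oxirane
Conditions: (S,S)-(salen)Co(OAc) [(S,S)-N,N′-bis(3,5-di-tert-butylsalicylidene)cyclohexane-1,2-diamine cobalt acetate] (2 mol %), H2O (0.55 equiv), THF, 0 °C → rt
Reagents that add atoms: none
Why: Hydrolytic kinetic resolution: two trivalent cobalt centres activate the oxirane and water cooperatively, and the (R)-enantiomer is hydrolysed at its CH2 carbon, so 16 is recovered at no more than half of the material. The stereocentre of 16 is thus selected by the chiral catalyst. The 4-O substituent, flanked by two ortho groups, is twisted out of conjugation, which should temper benzylic ionisation at cobalt.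

Step 11
Reactants: 17 2,4,6-trihydroxybenzaldehyde
Product: 18 2-hydroxy-4,6-bis(methoxymethoxy)benzaldehyde
Conditions: MOMCl (2.1 equiv), iPr2NEt, CH2Cl2, 0 °C
Reagents that add atoms: chloromethyl methyl ether, COCCl
Why: Selective O-alkylation: the hydroxyl hydrogen-bonded to the aldehyde is the least nucleophilic, so two equivalents of reagent take the para and the free ortho oxygen. This differentiates the two ortho oxygens of ring A.

Step 12
Reactants: 18 2-hydroxy-4,6-bis(methoxymethoxy)benzaldehyde
Product: 19 2,4-bis(methoxymethoxy)-6-{[2-(trimethylsilyl)ethoxy]methoxy}benzaldehyde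
Conditions: NaH, DMF, 0 °C; SEMCl, 0 °C → rt
Reagents that add atoms: 2-(trimethylsilyl)ethoxymethyl chloride, C[Si](C)(C)CCOCCl
Why: The chelated phenol is deprotonated irreversibly and alkylated (Williamson-type ether formation). The resulting acetal tolerates organolithium reagents like a methoxymethyl ether but can later be removed by fluoride alone.

Step 13
Reactants: 19 2,4-bis(methoxymethoxy)-6-{[2-(trimethylsilyl)ethoxy]methoxy}benzaldehyde; 20 propane-1,3-dithiol
Product: 21 2-[2,4-bis(methoxymethoxy)-6-{[2-(trimethylsilyl)ethoxy]methoxy}phenyl]-1,3-dithiane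
Conditions: I2 (5 mol %), CH2Cl2, 0 °C → rt; then aq. Na2S2O3–NaHCO3
Reagents that add atoms: none
Why: Dithioacetalisation under mild electrophilic catalysis in an aprotic solvent: the cation derived from the aldehyde is stabilised by three ring oxygens and forms far faster than the formaldehyde acetals can ionise.

Step 14
Reactants: 21 2-[2,4-bis(methoxymethoxy)-6-{[2-(trimethylsilyl)ethoxy]methoxy}phenyl]-1,3-dithiane; 16 (2S)-2-{3-[(2E)-3,7-dimethyl-7-(triethylsilyloxy)oct-2-en-1-yl]-4,5-bis(methoxymethoxy)phenyl}oxirane
Product: 23 (1R)-1-{3-[(2E)-3,7-dimethyl-7-(triethylsilyloxy)oct-2-en-1-yl]-4,5-bis(methoxymethoxy)phenyl}-2-{2-[2,4-bis(methoxymethoxy)-6-{[2-(trimethylsilyl)ethoxy]methoxy}phenyl]-1,3-dithian-2-yl}ethan-1-ol, via lithiated dithiane 22 (not isolated)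
Conditions: 21 (1.3 equiv), n-BuLi (1.25 equiv), THF, −78 → −30 °C; then 16, DMPU, −30 °C → rt; H2O
Reagents that add atoms: none
Why: n-BuLi removes the C2–H of the dithiane to give carbanion 22, a masked ring A acyl anion (Corey–Seebach umpolung), which opens the oxirane of 16 by SN2 at the unsubstituted CH2 and so forms C3–C4. The closest known reaction type is the opening of terminal and styrene-type oxiranes by 2-aryl-2-lithio-1,3-dithianes. No ring is closed and no stereocentre is created: the benzylic C–O bond is not touched, so the (S)-oxirane carbon becomes the (R)-carbinol of 23 with unchanged geometry, only the CIP ranking of its neighbours changing. Two selectivities are needed. The first is the site of metalation: the doubly sulfur-stabilised dithiane position must be lithiated in preference to the ring C–H positions flanked by acetal oxygens, which is secured by metalating cold, letting the anion settle at −30 °C before the oxirane is added, and keeping the dithiane in slight excess so that no n-BuLi remains. The second is the site of oxirane opening: the crowded, soft carbanion should attack the terminal carbon, and benzylic opening is disfavoured because no Lewis acid is added, DMPU sequesters the lithium cation, and the twisted 4-O substituent of ring B is a weak donor. The acetal ethers, the silyl ether and the remote alkene are inert to the carbanion.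

Step 15
Reactants: 23 (1R)-β-hydroxy dithiane bearing the silylethoxymethyl and triethylsilyl groups
Product: 24 2-{2-[(2R)-2-hydroxy-2-{3-[(2E)-7-hydroxy-3,7-dimethyloct-2-en-1-yl]-4,5-bis(methoxymethoxy)phenyl}ethyl]-1,3-dithian-2-yl}-3,5-bis(methoxymethoxy)phenol
Conditions: TBAF, H2N(CH2)2NH2, THF, 65 °C; aq. NH4Cl
Reagents that add atoms: none
Why: Fluoride-induced fragmentation: attack at silicon releases ethene, formaldehyde and the ring A phenoxide, and the same reagent cleaves the triethylsilyl ether, while methoxymethyl ethers and the dithiane are inert to fluoride. The diamine traps formaldehyde so that the electron-rich phenoxide is not hydroxymethylated; the carbinol centre is not involved.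

Step 16
Reactants: 24 phenol with (R)-benzylic carbinol and C4 dithiane
Product: 25 (2S)-2-{3-[(2E)-7-hydroxy-3,7-dimethyloct-2-en-1-yl]-4,5-bis(methoxymethoxy)phenyl}-5,7-bis(methoxymethoxy)spiro[chromane-4,2′-[1,3]dithiane]
Conditions: PPh3, DIAD, THF (0.01 M), 0 °C → rt
Reagents that add atoms: none
Why: Intramolecular Mitsunobu etherification: the secondary benzylic alcohol is activated as its alkoxyphosphonium ion and displaced by the phenoxide in a 6-exo-tet SN2 closure of ring C with inversion, so (R) becomes (2S). With C4 still a dithiane there is no acidic C3–H, which excludes elimination to a chalcone and base-induced ring opening; the tertiary alcohol cannot be activated.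

Step 17
Reactants: 25 (2S)-spiro dithiane flavan
Product: 26 (2S)-2-{3-[(2E)-7-hydroxy-3,7-dimethyloct-2-en-1-yl]-4,5-bis(methoxymethoxy)phenyl}-5,7-bis(methoxymethoxy)chroman-4-one
Conditions: MeI, CaCO3, MeCN–H2O (9:1), 45 °C
Reagents that add atoms: water, O
Why: Alkylative dithiane hydrolysis: S-methylation gives a sulfonium ion that opens to a thionium ion stabilised by ring A and is captured by water. Calcium carbonate neutralises the acid formed, so the medium is neither basic nor strongly acidic and C2 is not at risk.

Step 18
Reactants: 26 (2S)-tetrakis-O-methoxymethyl flavanone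
Product: 27 propolin B, (2S)-2-{3,4-dihydroxy-5-[(2E)-7-hydroxy-3,7-dimethyloct-2-en-1-yl]phenyl}-5,7-dihydroxychroman-4-one
Conditions: 3 M aq. HCl–MeOH (1:4), 40 °C
Reagents that add atoms: none
Why: Acid-catalysed acetal exchange with methanol removes all four methoxymethyl groups as dimethoxymethane. Dilute acid, the presence of water and moderate temperature are chosen to limit addition of the 4′-hydroxyl to the alkene and loss of the tertiary alcohol; a flavanone is configurationally stable in dilute acid.

## Compound list

1 | geranyl acetate, (2E)-3,7-dimethylocta-2,6-dien-1-yl acetate | CC(C)=CCC/C(C)=C/COC(C)=O | starting material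
2 | [(6E)-8-acetoxy-2-hydroxy-2,6-dimethyloct-6-en-3-yl]mercury acetate | CC(=O)OC/C=C(\C)CCC([Hg]OC(C)=O)C(C)(C)O | intermediate
3 | (2E)-7-hydroxy-3,7-dimethyloct-2-en-1-yl acetate | CC(=O)OC/C=C(\C)CCCC(C)(C)O | intermediate
4 | (2E)-3,7-dimethyl-7-(triethylsilyloxy)oct-2-en-1-yl acetate | CC(=O)OC/C=C(\C)CCCC(C)(C)O[Si](CC)(CC)CC | intermediate
5 | (2E)-3,7-dimethyl-7-(triethylsilyloxy)oct-2-en-1-ol | OC/C=C(\C)CCCC(C)(C)O[Si](CC)(CC)CC | intermediate
6 | {[(6E)-8-bromo-2,6-dimethyloct-6-en-2-yl]oxy}triethylsilane | BrC/C=C(\C)CCCC(C)(C)O[Si](CC)(CC)CC | intermediate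
7 | 5-bromovanillin (3-bromo-4-hydroxy-5-methoxybenzaldehyde) | COc1cc(C=O)cc(Br)c1O | starting material
8 | 3-bromo-4,5-dihydroxybenzaldehyde | O=Cc1cc(O)c(O)c(Br)c1 | intermediate
9 | 3-bromo-4,5-bis(methoxymethoxy)benzaldehyde | COCOc1cc(C=O)cc(Br)c1OCOC | intermediate
10 | 1-bromo-5-(dimethoxymethyl)-2,3-bis(methoxymethoxy)benzene | COCOc1cc(C(OC)OC)cc(Br)c1OCOC | intermediate
11 | [5-(dimethoxymethyl)-2,3-bis(methoxymethoxy)phenyl]lithium | COCOc1cc(C(OC)OC)cc([Li])c1OCOC | intermediate
12 | [5-(dimethoxymethyl)-2,3-bis(methoxymethoxy)phenyl]copper | COCOc1cc(C(OC)OC)cc([Cu])c1OCOC | intermediate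
13 | {[(6E)-8-[5-(dimethoxymethyl)-2,3-bis(methoxymethoxy)phenyl]-2,6-dimethyloct-6-en-2-yl]oxy}triethylsilane | C/C(=C\Cc1cc(C(OC)OC)cc(OCOC)c1OCOC)CCCC(C)(C)O[Si](CC)(CC)CC | intermediate
14 | 3-[(2E)-3,7-dimethyl-7-(triethylsilyloxy)oct-2-en-1-yl]-4,5-bis(methoxymethoxy)benzaldehyde | C/C(=C\Cc1cc(C=O)cc(OCOC)c1OCOC)CCCC(C)(C)O[Si](CC)(CC)CC | intermediate
15 | rac-2-{3-[(2E)-3,7-dimethyl-7-(triethylsilyloxy)oct-2-en-1-yl]-4,5-bis(methoxymethoxy)phenyl}oxirane | C/C(=C\Cc1cc(C2CO2)cc(OCOC)c1OCOC)CCCC(C)(C)O[Si](CC)(CC)CC | intermediate
16 | (2S)-2-{3-[(2E)-3,7-dimethyl-7-(triethylsilyloxy)oct-2-en-1-yl]-4,5-bis(methoxymethoxy)phenyl}oxirane | C/C(=C\Cc1cc([C@H]2CO2)cc(OCOC)c1OCOC)CCCC(C)(C)O[Si](CC)(CC)CC | intermediate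
17 | 2,4,6-trihydroxybenzaldehyde | O=Cc1c(O)cc(O)cc1O | starting material
18 | 2-hydroxy-4,6-bis(methoxymethoxy)benzaldehyde | O=Cc1c(O)cc(OCOC)cc1OCOC | intermediate
19 | 2,4-bis(methoxymethoxy)-6-{[2-(trimethylsilyl)ethoxy]methoxy}benzaldehyde | O=Cc1c(OCOCC[Si](C)(C)C)cc(OCOC)cc1OCOC | intermediate
20 | propane-1,3-dithiol | SCCCS | starting material
21 | 2-[2,4-bis(methoxymethoxy)-6-{[2-(trimethylsilyl)ethoxy]methoxy}phenyl]-1,3-dithiane | COCOc1cc(OCOC)c(C2SCCCS2)c(OCOCC[Si](C)(C)C)c1 | intermediate
22 | {2-[2,4-bis(methoxymethoxy)-6-{[2-(trimethylsilyl)ethoxy]methoxy}phenyl]-1,3-dithian-2-yl}lithium | COCOc1cc(OCOC)c(C2([Li])SCCCS2)c(OCOCC[Si](C)(C)C)c1 | intermediate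
23 | (1R)-1-{3-[(2E)-3,7-dimethyl-7-(triethylsilyloxy)oct-2-en-1-yl]-4,5-bis(methoxymethoxy)phenyl}-2-{2-[2,4-bis(methoxymethoxy)-6-{[2-(trimethylsilyl)ethoxy]methoxy}phenyl]-1,3-dithian-2-yl}ethan-1-ol | C/C(=C\Cc1cc([C@H](O)CC2(c3c(OCOC)cc(OCOC)cc3OCOCC[Si](C)(C)C)SCCCS2)cc(OCOC)c1OCOC)CCCC(C)(C)O[Si](CC)(CC)CC | intermediate
24 | 2-{2-[(2R)-2-hydroxy-2-{3-[(2E)-7-hydroxy-3,7-dimethyloct-2-en-1-yl]-4,5-bis(methoxymethoxy)phenyl}ethyl]-1,3-dithian-2-yl}-3,5-bis(methoxymethoxy)phenol | C/C(=C\Cc1cc([C@H](O)CC2(c3c(OCOC)cc(OCOC)cc3O)SCCCS2)cc(OCOC)c1OCOC)CCCC(C)(C)O | intermediate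
25 | (2S)-2-{3-[(2E)-7-hydroxy-3,7-dimethyloct-2-en-1-yl]-4,5-bis(methoxymethoxy)phenyl}-5,7-bis(methoxymethoxy)spiro[chromane-4,2′-[1,3]dithiane] | C/C(=C\Cc1cc([C@@H]2CC3(SCCCS3)c3c(OCOC)cc(OCOC)cc3O2)cc(OCOC)c1OCOC)CCCC(C)(C)O | intermediate
26 | (2S)-2-{3-[(2E)-7-hydroxy-3,7-dimethyloct-2-en-1-yl]-4,5-bis(methoxymethoxy)phenyl}-5,7-bis(methoxymethoxy)chroman-4-one | C/C(=C\Cc1cc([C@@H]2CC(=O)c3c(OCOC)cc(OCOC)cc3O2)cc(OCOC)c1OCOC)CCCC(C)(C)O | intermediate
27 | propolin B, (2S)-2-{3,4-dihydroxy-5-[(2E)-7-hydroxy-3,7-dimethyloct-2-en-1-yl]phenyl}-5,7-dihydroxychroman-4-one | C/C(=C\Cc1cc([C@@H]2CC(=O)c3c(O)cc(O)cc3O2)cc(O)c1O)CCCC(C)(C)O | target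

## Step count and least certain steps

Total: 18 steps. Longest linear sequence: 12 steps (steps 1–4, 8–10 and 14–18, from 1).

Step 14 (key step). The most likely failure is metalation at a ring C–H flanked by two acetal oxygens in place of the hindered dithiane C–H. A second risk is that the crowded carbanion reacts so slowly that the lithium cation isomerises the electron-rich aryl oxirane to an arylacetaldehyde or opens it at the benzylic carbon. The fallback sets out from 19 and 14, rejoins the route at 23, and makes the C2–C3 bond instead, so it needs neither the hindered carbanion nor the oxirane. Ohira–Bestmann homologation of 19 (dimethyl (1-diazo-2-oxopropyl)phosphonate, K2CO3, MeOH) gives terminal alkyne F1. Its lithium acetylide (n-BuLi, THF, −78 °C) adds to 14 to give propargylic alcohol F2, and MnO2 oxidises this to ynone F3. Double conjugate addition of 20 (NaOMe, MeOH–CH2Cl2) places both sulfur atoms on the carbon bearing ring A and gives β-keto dithiane F4. Oxazaborolidine-catalysed borane reduction ((S)-Me-CBS, BH3·SMe2, with the ring B aryl group as the large substituent) should then give 23.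

Step 10. The most likely failure is insufficient rate difference between the enantiomers, or cobalt-promoted rearrangement and non-selective benzylic opening of the electron-rich aryl oxirane; in any case half of the material is lost. The fallback sets out from 14 and rejoins at 16 without discarding material. Chloromethyllithium (ICH2Cl, n-BuLi, THF, −78 °C, cold acetic acid quench) adds to 14 to give racemic chlorohydrin F5. Dess–Martin oxidation gives α-chloro ketone F6, and (S)-Me-CBS with BH3·SMe2 reduces it to (S)-chlorohydrin F7. K2CO3 in MeOH closes F7 to 16 without touching the stereocentre.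

Step 16. The most likely failure is ionisation of the activated benzylic C–O bond, with partial loss of configuration, if closure is slowed by the peri interaction between the spiro dithiane and the 5-O substituent; elimination to a styrene is a lesser risk. The fallback sets out from 24 and rejoins at 26 by reversing the order of the two operations. The dithiane is hydrolysed first (MeI, CaCO3, aq. MeCN) to 2′-hydroxy β-hydroxy ketone F8, in which C4 is planar. Mitsunobu closure of F8 (PPh3, DIAD, toluene, −20 °C) then gives 26 directly. This is the second choice because base-induced elimination to a chalcone becomes possible.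

Step 8. The most likely failure is attack at the γ-carbon of the allylic bromide, erosion of the E geometry, or protonation or homocoupling of the aryl metal. The fallback sets out from 10 and rejoins at 14 by a palladium π-allyl pathway. Aryllithium 11 is trapped with 2-isopropoxy-4,4,5,5-tetramethyl-1,3,2-dioxaborolane to give aryl pinacol boronate F9. Suzuki–Miyaura allyl–aryl coupling of F9 with 6 (Pd(dppf)Cl2, K3PO4, THF–H2O, 50 °C) should join the aryl group to the less substituted allyl terminus and give 13, which the citric acid work-up of step 8 converts into 14.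

Step 18. The most likely failure is acid-promoted addition of the 4′-hydroxyl across the C2″=C3″ alkene (chroman formation) or ionisation of the tertiary alcohol. The fallback sets out from 26 and rejoins at 27 by a non-protic acetal cleavage. TMSOTf with 2,2′-bipyridyl (MeCN, 0 °C) converts the aryl methoxymethyl ethers into aryl trimethylsilyl ethers and silylates the tertiary alcohol, giving pentakis(trimethylsilyl) ether F10. Hydrolysis of F10 in aqueous methanol buffered near pH 5 gives 27.

## Further compounds

F1 | step 14 | 2-ethynyl-1,5-bis(methoxymethoxy)-3-{[2-(trimethylsilyl)ethoxy]methoxy}benzene | C#Cc1c(OCOCC[Si](C)(C)C)cc(OCOC)cc1OCOC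
F2 | step 14 | rac-1-{3-[(2E)-3,7-dimethyl-7-(triethylsilyloxy)oct-2-en-1-yl]-4,5-bis(methoxymethoxy)phenyl}-3-[2,4-bis(methoxymethoxy)-6-{[2-(trimethylsilyl)ethoxy]methoxy}phenyl]prop-2-yn-1-ol | C/C(=C\Cc1cc(C(O)C#Cc2c(OCOCC[Si](C)(C)C)cc(OCOC)cc2OCOC)cc(OCOC)c1OCOC)CCCC(C)(C)O[Si](CC)(CC)CC
F3 | step 14 | 1-{3-[(2E)-3,7-dimethyl-7-(triethylsilyloxy)oct-2-en-1-yl]-4,5-bis(methoxymethoxy)phenyl}-3-[2,4-bis(methoxymethoxy)-6-{[2-(trimethylsilyl)ethoxy]methoxy}phenyl]prop-2-yn-1-one | C/C(=C\Cc1cc(C(=O)C#Cc2c(OCOCC[Si](C)(C)C)cc(OCOC)cc2OCOC)cc(OCOC)c1OCOC)CCCC(C)(C)O[Si](CC)(CC)CC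
F4 | step 14 | 1-{3-[(2E)-3,7-dimethyl-7-(triethylsilyloxy)oct-2-en-1-yl]-4,5-bis(methoxymethoxy)phenyl}-2-{2-[2,4-bis(methoxymethoxy)-6-{[2-(trimethylsilyl)ethoxy]methoxy}phenyl]-1,3-dithian-2-yl}ethan-1-one | C/C(=C\Cc1cc(C(=O)CC2(c3c(OCOC)cc(OCOC)cc3OCOCC[Si](C)(C)C)SCCCS2)cc(OCOC)c1OCOC)CCCC(C)(C)O[Si](CC)(CC)CC
F5 | step 10 | rac-2-chloro-1-{3-[(2E)-3,7-dimethyl-7-(triethylsilyloxy)oct-2-en-1-yl]-4,5-bis(methoxymethoxy)phenyl}ethan-1-ol | C/C(=C\Cc1cc(C(O)CCl)cc(OCOC)c1OCOC)CCCC(C)(C)O[Si](CC)(CC)CC
F6 | step 10 | 2-chloro-1-{3-[(2E)-3,7-dimethyl-7-(triethylsilyloxy)oct-2-en-1-yl]-4,5-bis(methoxymethoxy)phenyl}ethan-1-one | C/C(=C\Cc1cc(C(=O)CCl)cc(OCOC)c1OCOC)CCCC(C)(C)O[Si](CC)(CC)CC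
F7 | step 10 | (1S)-2-chloro-1-{3-[(2E)-3,7-dimethyl-7-(triethylsilyloxy)oct-2-en-1-yl]-4,5-bis(methoxymethoxy)phenyl}ethan-1-ol | C/C(=C\Cc1cc([C@H](O)CCl)cc(OCOC)c1OCOC)CCCC(C)(C)O[Si](CC)(CC)CC
F8 | step 16 | (3R)-3-hydroxy-3-{3-[(2E)-7-hydroxy-3,7-dimethyloct-2-en-1-yl]-4,5-bis(methoxymethoxy)phenyl}-1-[2-hydroxy-4,6-bis(methoxymethoxy)phenyl]propan-1-one | C/C(=C\Cc1cc([C@H](O)CC(=O)c2c(O)cc(OCOC)cc2OCOC)cc(OCOC)c1OCOC)CCCC(C)(C)O
F9 | step 8 | 2-[5-(dimethoxymethyl)-2,3-bis(methoxymethoxy)phenyl]-4,4,5,5-tetramethyl-1,3,2-dioxaborolane | COCOc1cc(C(OC)OC)cc(B2OC(C)(C)C(C)(C)O2)c1OCOC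
F10 | step 18 | (2S)-5,7-bis(trimethylsilyloxy)-2-{3-[(2E)-3,7-dimethyl-7-(trimethylsilyloxy)oct-2-en-1-yl]-4,5-bis(trimethylsilyloxy)phenyl}chroman-4-one | C/C(=C\Cc1cc([C@@H]2CC(=O)c3c(O[Si](C)(C)C)cc(O[Si](C)(C)C)cc3O2)cc(O[Si](C)(C)C)c1O[Si](C)(C)C)CCCC(C)(C)O[Si](C)(C)C
A1 | alternative 1 | (2S)-2-{3-[(2E)-7-hydroxy-3,7-dimethyloct-2-en-1-yl]-4,5-bis(methoxymethoxy)phenyl}-5,7-bis(methoxymethoxy)chroman-4-ol (either C4 epimer) | C/C(=C\Cc1cc([C@@H]2CC(O)c3c(OCOC)cc(OCOC)cc3O2)cc(OCOC)c1OCOC)CCCC(C)(C)O
A2 | alternative 1 | (3S)-1-[2-bromo-4,6-bis(methoxymethoxy)phenyl]-3-{3-[(2E)-7-hydroxy-3,7-dimethyloct-2-en-1-yl]-4,5-bis(methoxymethoxy)phenyl}propane-1,3-diol | C/C(=C\Cc1cc([C@@H](O)CC(O)c2c(Br)cc(OCOC)cc2OCOC)cc(OCOC)c1OCOC)CCCC(C)(C)O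
A3 | alternative 2 | ethyl (4E)-6-[2,3-bis(methoxymethoxy)phenyl]-4-methylhex-4-enoate | CCOC(=O)CC/C(C)=C/Cc1cccc(OCOC)c1OCOC
A4 | alternative 2 | 1-[2,3-bis(methoxymethoxy)phenyl]-3-methylbut-3-en-2-ol | C=C(C)C(O)Cc1cccc(OCOC)c1OCOC
A5 | alternative 3 | (2S)-tetrakis-O-methoxymethyl propolin B (identical with 26) | C/C(=C\Cc1cc([C@@H]2CC(=O)c3c(OCOC)cc(OCOC)cc3O2)cc(OCOC)c1OCOC)CCCC(C)(C)O
A6 | alternative 3 | 2-{3-[(2E)-7-hydroxy-3,7-dimethyloct-2-en-1-yl]-4,5-bis(methoxymethoxy)phenyl}-5,7-bis(methoxymethoxy)-4H-chromen-4-one | C/C(=C\Cc1cc(-c2cc(=O)c3c(OCOC)cc(OCOC)cc3o2)cc(OCOC)c1OCOC)CCCC(C)(C)O
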